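**Retrosynthetic overview**
1. Ring numbering: C1 (C=O beside C6–H), C2 (C–OH), C3 (C–pentadecadienyl), C4 (C=O), C5 (C–OMe), C6 (C–H). Enabling feature: C1, C2, C4 and C5 all carry oxygen, so the 2-hydroxy-1,4-benzoquinone ring is the enol of a cyclohex-5-ene-1,2,4-trione in which C1–C2 is an oxalyl unit and C3 is the α-carbon of the C4 ketone; the ring can be closed by acylation alone, at the quinone oxidation level.
2. Key disconnections: C3–C2 (ring-closing Claisen condensation) and C6–C1 (C-acylation of an enol ether), made in one pot from the acyclic 2-methoxy-3-silyloxy-1,3-diene 9 (C3 to C6, OMe already on C5, silyl group as temporary activator) and methyl chlorooxoacetate 10 (C1–C2).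
3. Diene 9 ⇐ α-methoxy enone 8 ⇐ Weinreb amide 5 + 1-methoxyvinyllithium.
4. Chain: 5 ⇐ Z-selective semihydrogenation of skipped diyne 4 ⇐ copper-mediated coupling of alkyne 2 (from undec-10-ynoic acid 1) with 1-bromohex-2-yne 3.
5. Order of ring formation: the quinone ring is the only ring and is formed last.

Key step: step 6

Remark: the silyl enol ether double bond of 9 and 11 is written Z, the usual result of amine/silyl triflate enolisation; this geometry is lost in step 6 and does not affect the outcome.

Step 1
Reactants: 1 undec-10-ynoic acid
Product: 2 N-methoxy-N-methylundec-10-ynamide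
Conditions: CDI, CH2Cl2, rt; then MeNH(OMe)·HCl, rt
Reagents that add atoms: N,O-dimethylhydroxylamine hydrochloride, CNOC.Cl
Why: Activation of the acid as its acyl imidazolide and aminolysis (Weinreb amide formation) should proceed without touching the terminal alkyne.

Step 2
Reactants: 2 N-methoxy-N-methylundec-10-ynamide; 3 1-bromohex-2-yne
Product: 4 N-methoxy-N-methylheptadeca-10,13-diynamide
Conditions: CuI, NaI, Cs2CO3, DMF, rt
Reagents that add atoms: none
Why: The copper acetylide formed under carbonate base displaces the propargylic bromide (copper-mediated alkyne–propargyl halide coupling) and should give the 1,4-diyne without isomerisation or reaction at the amide.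

Step 3
Reactants: 4 N-methoxy-N-methylheptadeca-10,13-diynamide
Product: 5 (10Z,13Z)-N-methoxy-N-methylheptadeca-10,13-dienamide
Conditions: H2 (1 atm), Pd/CaCO3 poisoned with Pb(OAc)2, quinoline, EtOAc, rt, stopped after uptake of 2 equiv H2
Reagents that add atoms: none
Why: Partial hydrogenation on lead-poisoned palladium (Lindlar reduction) delivers both hydrogens to one face of each alkyne on the catalyst surface, which sets the 10Z and 13Z geometry, while quinoline suppresses over-reduction.

Step 4
Reactants: 5 (10Z,13Z)-N-methoxy-N-methylheptadeca-10,13-dienamide; 6 methyl vinyl ether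
Product: 8 (12Z,15Z)-2-methoxynonadeca-1,12,15-trien-3-one, via 1-methoxyvinyllithium 7 (not isolated)
Conditions: 6, tBuLi, THF, −78 → 0 °C; then 5, −78 → −20 °C; pH 7 phosphate buffer
Reagents that add atoms: none
Why: α-Lithiation of the enol ether gives an acyl anion equivalent that undergoes acyl substitution at the N-methoxy-N-methyl amide (Weinreb ketone synthesis), which stops at the ketone stage and should leave the Z alkenes untouched at low temperature.

Step 5
Reactants: 8 (12Z,15Z)-2-methoxynonadeca-1,12,15-trien-3-one
Product: 9 tert-butyl({(3Z,12Z,15Z)-2-methoxynonadeca-1,3,12,15-tetraen-3-yl}oxy)dimethylsilane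
Conditions: TBSOTf, Et3N, CH2Cl2, −78 → 0 °C
Reagents that add atoms: tert-butyldimethylsilyl trifluoromethanesulfonate, CC(C)(C)[Si](C)(C)OS(=O)(=O)C(F)(F)F
Why: Soft enolisation and O-silylation (silyl triflate with amine base) at the only enolisable position, the CH2 that becomes C3, turns the electron-poor α-methoxy enone into an electron-rich 2-methoxy-3-silyloxy-1,3-diene whose CH2 terminus can be acylated.

Step 6
Reactants: 9 tert-butyl({(3Z,12Z,15Z)-2-methoxynonadeca-1,3,12,15-tetraen-3-yl}oxy)dimethylsilane; 10 methyl chlorooxoacetate
Product: 12 sorgoleone-360, via acylated silyl dienol ether 11 (not isolated)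
Conditions: 10, pyridine, CH2Cl2, −78 → 0 °C; then NaOMe, MeOH, −20 °C → rt; aq. HCl to pH 3
Reagents that add atoms: none
Why: Proposed new method: the unsubstituted CH2 terminus of the 2-methoxy-3-silyloxy-1,3-diene (future C6) attacks the acid chloride carbon of 10 as an enol ether does, and the methoxy-stabilised allyl cation loses a proton to pyridine to give 11; the closest known reaction types are the C-acylation of alkyl enol ethers with alkyl chlorooxoacetates or oxalyl chloride and the cyclocondensation of bis(silyl enol ethers) with oxalyl chloride. Methoxide then cleaves the O–Si bond, and the enolate carbon so released (future C3, bearing the chain) attacks the α-keto ester carbon (future C2) in a ring-closing Claisen condensation, the ring-forming event of the classical double Claisen route from oxalate to 2,5-dihydroxyquinones. The six-membered ring closes in the 6-(enolendo)-exo-trig mode, and the cyclohex-5-ene-1,2,4-trione formed enolises at once to the 2-hydroxy-1,4-benzoquinone, whose deprotonation by methoxide makes the closure irreversible and removes any need for a redox step. No stereocentre is created, and the two Z alkenes of the chain lie far from the reacting atoms and are inert to pyridine and methoxide. The step needs site selectivity in the acylation (C6 before C3), which the unhindered CH2 terminus, the bulky silyl group beside C3 and the better donor (OMe) on the carbon that turns cationic should secure; because the ester end of 10 reacts only with the enolate released later, the C3–C2 bond is then necessarily the ring-closing one. It also needs the six-ring Claisen closure to beat a five-ring aldol addition of C3 to the C1 ketone, which should hold because the aldol is reversible whereas the Claisen product is drained as its anion, and because methoxide exchange at C5 and at the ester is degenerate and only equilibrates the enol ether geometry.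

**Compound list**
1 | undec-10-ynoic acid | C#CCCCCCCCCC(=O)O | starting material
2 | N-methoxy-N-methylundec-10-ynamide | C#CCCCCCCCCC(=O)N(C)OC | intermediate
3 | 1-bromohex-2-yne | CCCC#CCBr | starting material
4 | N-methoxy-N-methylheptadeca-10,13-diynamide | CCCC#CCC#CCCCCCCCCC(=O)N(C)OC | intermediate
5 | (10Z,13Z)-N-methoxy-N-methylheptadeca-10,13-dienamide | CCC/C=C\C/C=C\CCCCCCCCC(=O)N(C)OC | intermediate
6 | methyl vinyl ether (methoxyethene) | COC=C | starting material
7 | 1-methoxyvinyllithium | [Li]C(=C)OC | intermediate
8 | (12Z,15Z)-2-methoxynonadeca-1,12,15-trien-3-one | CCC/C=C\C/C=C\CCCCCCCCC(=O)C(OC)=C | intermediate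
9 | tert-butyl({(3Z,12Z,15Z)-2-methoxynonadeca-1,3,12,15-tetraen-3-yl}oxy)dimethylsilane | CCC/C=C\C/C=C\CCCCCCC/C=C(\O[Si](C)(C)C(C)(C)C)C(OC)=C | intermediate
10 | methyl chlorooxoacetate | COC(=O)C(=O)Cl | starting material
11 | methyl (3E,5Z,14Z,17Z)-5-{[tert-butyl(dimethyl)silyl]oxy}-4-methoxy-2-oxohenicosa-3,5,14,17-tetraenoate | CCC/C=C\C/C=C\CCCCCCC/C=C(\O[Si](C)(C)C(C)(C)C)/C(OC)=C\C(=O)C(=O)OC | intermediate
12 | sorgoleone-360, 2-hydroxy-5-methoxy-3-[(8Z,11Z)-pentadeca-8,11-dien-1-yl]cyclohexa-2,5-diene-1,4-dione | CCC/C=C\C/C=C\CCCCCCCC1=C(O)C(=O)C=C(OC)C1=O | target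

**Step count and risks**
Total step count: 6. Longest linear sequence: 6 steps (1 → 2 → 4 → 5 → 8 → 9 → 12).

Steps most likely to fail:

1. Step 6 (proposed new method). What may go wrong: acylation at the substituted silyl enol ether terminus instead of the CH2 terminus, or loss of the silyl group before acylation so that the unreactive enone returns; either way the ring does not close. Fallback with known chemistry, which sets out from 8, comes back at 12 and also bypasses step 5: hydrolysis of the methyl enol ether of 8 (dilute HCl, THF–H2O) would give (12Z,15Z)-nonadeca-12,15-diene-2,3-dione F1. Slow addition of F1 to dimethyl oxalate and NaOMe in MeOH should give, by Claisen condensation at the methyl group, open-chain methyl (14Z,17Z)-2,4,5-trioxohenicosa-14,17-dienoate F2 (as its enolate, not isolated). A second, ring-closing Claisen condensation on the same C3–C2 bond should then give 2,5-dihydroxy-3-[(8Z,11Z)-pentadeca-8,11-dien-1-yl]cyclohexa-2,5-diene-1,4-dione F3 (the classical double Claisen route to 2,5-dihydroxyquinones). Acid-catalysed methanolysis of the less hindered vinylogous acid, the hydroxyl beside the ring C–H (MeOH, BF3·OEt2, conditions that skipped Z,Z-dienes tolerate in fatty acid methyl ester preparation), would then give 12.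

2. Step 3. What may go wrong: over-reduction to monoenes, Z-to-E isomerisation or stalling at the enyne stage on the palladium surface, giving mixtures that are hard to separate. Fallback, which sets out from 4 and comes back at 5: stoichiometric syn-hydroboration of both alkynes with dicyclohexylborane (THF, 0 °C, where the amide reacts far more slowly than the alkynes) would give (10Z,13Z)-11,13-bis(dicyclohexylboranyl)-N-methoxy-N-methylheptadeca-10,13-dienamide F4 (one representative of the boron regioisomers). Protonolysis of the C–B bonds with acetic acid proceeds with retention and can neither over-reduce nor isomerise.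

3. Step 4. What may go wrong: deprotonation of the amide α-CH2 by the basic alkenyllithium (return of 5) and hydrolytic loss of the methyl enol ether during work-up. Fallback, which sets out from 5 and comes back at 8: reduction of 5 with iBu2AlH (−78 °C) would give (10Z,13Z)-heptadeca-10,13-dienal F5. Addition of 7 to this far more electrophilic aldehyde would give racemic (12Z,15Z)-2-methoxynonadeca-1,12,15-trien-3-ol F6, and oxidation of the allylic alcohol (MnO2, or Dess–Martin periodinane buffered with pyridine) would give 8.

**Further compounds**
F1 | step 6 | (12Z,15Z)-nonadeca-12,15-diene-2,3-dione | CCC/C=C\C/C=C\CCCCCCCCC(=O)C(C)=O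
F2 | step 6 | methyl (14Z,17Z)-2,4,5-trioxohenicosa-14,17-dienoate | CCC/C=C\C/C=C\CCCCCCCCC(=O)C(=O)CC(=O)C(=O)OC
F3 | step 6 | 2,5-dihydroxy-3-[(8Z,11Z)-pentadeca-8,11-dien-1-yl]cyclohexa-2,5-diene-1,4-dione | CCC/C=C\C/C=C\CCCCCCCC1=C(O)C(=O)C=C(O)C1=O
F4 | step 3 | (10Z,13Z)-11,13-bis(dicyclohexylboranyl)-N-methoxy-N-methylheptadeca-10,13-dienamide | CCC/C=C(/B(C1CCCCC1)C1CCCCC1)C/C(B(C1CCCCC1)C1CCCCC1)=C\CCCCCCCCC(=O)N(C)OC
F5 | step 4 | (10Z,13Z)-heptadeca-10,13-dienal | CCC/C=C\C/C=C\CCCCCCCCC=O
F6 | step 4 | (12Z,15Z)-2-methoxynonadeca-1,12,15-trien-3-ol (racemic) | CCC/C=C\C/C=C\CCCCCCCCC(O)C(OC)=C
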